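The readings come from a simulation from invented constants; noise was put on by code.

If a chain of two stages runs in a closed flask and its first stage ends early, the late slope of the product curve follows from one number, how fast the slower stage clears what stands before it; the knee and the level have to be drawn apart from it.

| flask | starting material | free catalyst | temperature | remark | time |
|---|---|---|---|---|---|
| red | 0.30 M | 59 mM | 30 °C | run made earlier |  |
| amber | 0.30 M | 92 mM | 45 °C | run made earlier |  |
| green | 0.15 M | 42 mM | 30 °C | run made earlier |  |
| Tuesday's | 0.30 M | 42 mM | 55 °C |  | 50 min |
| Wednesday's | 0.30 M | 42 mM | 35 °C |  | 50 min |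
| Monday's | 0.30 M | 42 mM |  | at 35 °C until 25 min, from then on at 55 °C | 50 min |

| run | time / min | product / % |
|---|---|---|
| red | 15.0 | 1.1 |
| red | 30.0 | 3.6 |
| red | 40.0 | 5.2 |
| red | 50.0 | 7.4 |
| red | 80.0 | 14.4 |
| red | 150 | 32.0 |
| red | 180 | 38.1 |
| amber | 8.00 | 4.8 |
| amber | 12.0 | 9.4 |
| amber | 20.0 | 18.7 |
| amber | 25.0 | 24.4 |
| amber | 40.0 | 40.1 |
| amber | 60.0 | 56.2 |
| amber | 90.0 | 71.9 |
| green | 15.0 | 0.2 |
| green | 50.0 | 5.9 |
| green | 90.0 | 13.9 |
| green | 150 | 28.2 |
| green | 180 | 34.3 |

(readings scatter by 0.5 percentage points)

- on the list of suspects stand: starting material -> intermediate; starting material + free catalyst -> spent catalyst; free catalyst + intermediate -> free catalyst + product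

* the best flask by amount of product, in percent of the starting material charged; "all alike" if 1.5 percentage points covers them all (Tuesday's / Wednesday's / Monday's / all alike)
* amount of product at the end, in percent of the starting material charged, Tuesday's
* amount of product at the end, in percent of the starting material charged, Wednesday's
* amount of product at the end, in percent of the starting material charged, Monday's

The amber tail told me that number. From 60.0 min to 90.0 min, what was not yet product shrank at 0.0148 /min, and the red tail from 150 min to 180 min shrank at 0.00313 /min. The readings scarcely say which stage is the slow one. I took it to be the catalyst's stage, from intermediate to product, and reckoned per amount of catalyst charged. That gave a factor of 3.03 from the red temperature to the amber one, and I carried it on at a steady factor per degree. So Tuesday's clearing rate, the fraction of the unfinished material turned into product each minute, came to 0.0141 /min, a clearing time of 70.7 min.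

Then I drew Tuesday's curve. It starts flat. Amber's straight stretch, run backwards, meets zero at 3.91 min, and I took that as the knee, which is far shorter than the clearing time. Using the knee as the time of the first stage, the intermediate crosses from growing to shrinking near 12.0 min. Past that crossing, in my reckoning for Tuesday's, the clearing is the rate-limiting step, and the slope stays near 0.0141 /min of the unfinished material. The level lies near the whole charge, less at most the 14.0% that can leave with the catalyst. Counting from zero, I expected 50.7% at 50 min.

The forecast said Tuesday's would be best, with 75%, 12.8% and 54%: “Catalyst poisoning looks small but is poorly defined”. My Tuesday's figure is lower than its figure.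

Tuesday's gave 52.8%, Wednesday's 10.6% and Monday's 32.8%, so Tuesday's was best, but at 50.0 min Tuesday's still held 43.5% as intermediate. On Monday's, 3.74% was product at the change of temperature, and the clearing rate over the remaining time gives 32.4% against the 32.8% found.

    starting material → intermediate (k = 5.13 × 10⁻⁴ /s, Ea = 86.0 kJ/mol)
    starting material + free catalyst → spent catalyst (k = 7.28 × 10⁻⁴ /M/s, Ea = 74.0 kJ/mol)
    free catalyst + intermediate → free catalyst + product (k = 0.00244 /M/s, Ea = 56.0 kJ/mol)
    (constants at 35 °C)

For Tuesday's flask left until 20 min, the same clearing rate gives 24.6%, and the computed flask stands at 23.6%.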